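**Conventions and assumption**

- Guaiane numbering is used throughout: five-membered ring C1–C5, seven-membered ring C5–C10 and C1, C11–C13 on C7, C14 on C10, C15 on C4. β is the face of the C10 methyl group, α the other face.
- Assumption: (2S)-4-methoxy-2-methyl-4-oxobutanoic acid (the 4-methyl half ester of (S)-methylsuccinic acid) is taken as a catalogue compound.

## Analysis of the target

Compound 42 is a guaiane: a cyclopentenone (C1–C5, ketone at C3, tetrasubstituted C4=C5 bond carrying the C15 methyl) fused through C1 and C5 to a cycloheptane (C5–C10, C1). It has five stereocentres, C1 (R), C6 (R), C7 (S), C8 (R) and C10 (S). The C6 hydroxyl, the C7 2-acetoxypropan-2-yl group, the C8 angelate and the C10 methyl all lie on the β face; the tertiary C1 hydroxyl lies on the α face. The sensitive groups are the angelate (Z to E isomerisation), the β-hydroxy ketone C1(OH)–C2–C3(=O) (retro-aldol opening), and the 1,3-related oxygens on C6, C8 and C11 (acyl migration). The difficulty is the contiguous all-cis C6/C7/C8 array on a seven-membered ring, set between a quaternary carbinol of the opposite face and the C10 methyl, with three oxygens that must end up free, angeloylated and acetylated. The strategy rests on C7: it carries C11, which at carboxyl level is an acid carbon flanked by the carbinol carbons C6 and C8. C6–C7 is then the bond formed by an ester-enolate [3,3] shift, provided C11 is the carbonyl of a lactone whose ring oxygen sits on C1 and C5=C6 is an enol ether on C1. That seven-membered lactone (C11, C7, C8, C9, C10, C1, O) folds into the carbocycle and leaves a C1=C5 alkene exactly where the five-membered ring has to be built.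

## Retrosynthetic reasoning

**42 ⇒ 41 ⇒ 38 + 39.** The benzyl–oxygen bond at C6 and then the acyl–oxygen bond at C8 are cut first. The angelate isomerises easily, so it is introduced from acid 39 as late as possible; the C6 hydroxyl is freed last under neutral oxidative conditions that allow no acyl migration. Forward, only the secondary C8 hydroxyl of diol 38 must be acylated, the tertiary C1 hydroxyl being too hindered.

**38 ⇒ 37 ⇒ 35 (through 36).** The C1–O bond is cut. C1 is the γ-carbon of the enone, so the hydroxyl can come from oxidation of dienol ether 36, in which C1 is planar. This is preferred to a carbon nucleophile adding to a C1 ketone, which would have to enter next to the C10 methyl on the crowded β face; here the oxidant only has to choose the open α face.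

**35 ⇒ 33 ⇒ 32 ⇒ 31 ⇒ 30.** The five-membered ring is removed in two stages. C4 with its methyl is taken out (forward: one-carbon ring expansion of a cyclobutanone), then C1–C2 and C3–C5 are cut (forward: ketene [2+2] cycloaddition to the C1=C5 alkene of 30). This annulation needs nothing but the alkene the key step leaves behind, and all stereocentres it creates are erased on the way to 35 and 37.

**30 ⇒ 29 ⇒ 27 ⇒ 26.** The two C11 methyls and the acetate are removed, which reveals the carboxyl carbon on C7. Forward, the ester must take up two methyl groups without β-elimination of the flanking C6 and C8 oxygens, and the tertiary alcohol is acetylated while no other hydroxyl is free.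

**26 ⇒ 23 (key disconnection).** C6–C7 is cut and C1 is reconnected to the carboxyl oxygen, giving lactone 23. This one operation accounts for the carbocycle, for C6 and C7, and for the position of the alkene. The forward reaction must form the cyclic silyl ketene acetal 24 without loss of the C8 oxygen and pass through a boat-like transition state.

**23 ⇒ 21 + 22, 21 ⇒ 20.** The enol ether C–O bond is cut to alkenylboronate 21 and alcohol 22, and 21 goes back to alkyne 20 by hydroboration. Cutting here means the acid-labile 3-alkoxyallyl ester exists only in the step before the rearrangement, and the (E)-geometry follows from syn hydroboration of a terminal alkyne.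

**20 ⇒ 18 ⇒ 17 ⇒ 16 ⇒ 13 + 14.** The lactone C–O bond is opened to hydroxy acid 18. The C1 carbinol is traced to ynone 16, because an alkynyl ketone is reduced under reliable catalyst control. The C1–C5 bond is cut between amide 13 and alkyne 14. C1 is a sacrificial centre whose only task is to put the C5=C6 unit trans to the C8 silyloxy group on the lactone ring.

**13 ⇒ 11 ⇒ 8 ⇒ 7 ⇒ 3 + 4, 3 ⇒ 2 ⇒ 1.** The C8 carbinol comes from β-keto ester 7 by asymmetric hydrogenation, and the C7–C8 bond from acylation of malonate 4 by acid 3. C10 is bought with 1. The C1 carboxyl travels as a tert-butyl ester (2, 3, 7, 8) so that the new C8 hydroxyl cannot close a γ-lactone onto it.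

## Alternatives that were turned down

**Alternative 1:** The seven-membered ring is cut at C1–C10 and C9–C10. Meso cyclohexanone A1 would be expanded by a methyl-bearing diazoalkane under a chiral Sc(OTf)3–ligand Lewis acid (trivalent scandium) to cycloheptanone A2.
- For: A1 is symmetric and short to make. The all-cis C6/C7/C8 array comes from symmetry. One catalytic step creates the ring size, C10 and the desymmetrisation. In steps to the seven-membered ring it is better than the chosen route.
- Against: both the choice between enantiotopic methylenes and the C10 configuration rest on the catalyst, with a small, fast-reacting diazoalkane prone to uncatalysed background reaction. A2 is a ketone that can be homologated again. A2 also has C1 as ketone and C5 as methylene, so the whole cyclopentenone is still missing, and a carbon nucleophile would have to add to C1 from the β face beside the C10 methyl.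
- Comparison: the chosen strategy is longer but takes C10 from the pool, relays C6 and C7 inside the molecule, and ends with an alkene at C1–C5 that is ready for annulation.

**Alternative 2:** The C1–C2 bond is cut. Diazoketone A3 would give, with Rh2(OAc)4, a carbene that inserts into the C1–H bond to close cyclopentanone A4.
- For: 1,5-insertion into a tertiary, oxygen-activated C–H bond is the favoured mode and goes with retention. The quaternary C1 carbinol would thus come stereospecifically from a secondary carbinol. On this point the alternative is stronger than the chosen route, which depends on facial selectivity in an oxidation.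
- Against: A3 must already carry seven stereocentres on a cycloheptane. The carbene can also attack the C6–H bond, the benzyl ether oxygen or the aryl ring. A4 is saturated at C4–C5, so a tetrasubstituted enone must be introduced late, next to a β-silyloxy ketone that eliminates easily.
- Comparison: the chosen route offers acyclic, catalyst-controlled stereocentres, fewer centres to carry, and the enone in place before the C1 oxygen is introduced.

**Alternative 3:** C1–C5, C2–C3 and C3–C4 are cut at once. Allene-yne A5 would cyclise with CO under [Rh(CO)2Cl]2 (monovalent rhodium) at the distal allene double bond to dienone A6, closing both rings.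
- For: it is the most step-economic ring construction of all, from a linear precursor with only three stereocentres. It is clearly stronger on step count and convergence.
- Against: in A6 both C10 and C1 are sp2 carbons. The C10 methyl centre and the C1 carbinol must then be made by a formal hydration of the C1=C10 bond of an extended dienone, with regiocontrol and two configurations to be set without a controlling element nearby.
- Comparison: the chosen strategy fixes C10 at the start and creates C1 on a system in which one face is clearly blocked.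

Key step: step 13

## Route

Step 1
Reactants: 1 (2S)-4-methoxy-2-methyl-4-oxobutanoic acid
Product: 2 1-tert-butyl 4-methyl (2S)-2-methylbutanedioate
Conditions: t-BuOC(=NH)CCl3, BF3·OEt2 (cat.), cyclohexane/CH2Cl2, rt
Reagents that add atoms: tert-butyl 2,2,2-trichloroacetimidate, CC(C)(C)OC(=N)C(Cl)(Cl)Cl
Why: Acid-catalysed tert-butyl transfer from the trichloroacetimidate esterifies the acid without base, so C10 is untouched; the tert-butyl ester is chosen because it will not lactonise with the later C8 hydroxyl.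

Step 2
Reactants: 2 1-tert-butyl 4-methyl (2S)-2-methylbutanedioate
Product: 3 (3S)-4-tert-butoxy-3-methyl-4-oxobutanoic acid
Conditions: LiOH·H2O (1.1 equiv), THF/H2O, 0 °C; then 1 M HCl
Reagents that add atoms: lithium hydroxide, [Li+].[OH-]
Why: Saponification takes the unhindered methyl ester and leaves the tert-butyl ester; at 0 °C with one equivalent of hydroxide the centre α to the tert-butyl ester should not epimerise.

Step 3
Reactants: 3 (3S)-4-tert-butoxy-3-methyl-4-oxobutanoic acid; 4 potassium methyl malonate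
Product: 7 1-tert-butyl 6-methyl (2S)-2-methyl-4-oxohexanedioate, via acyl imidazolide 5 (not isolated), via acylmalonate 6 (not isolated)
Conditions: 1,1'-carbonyldiimidazole (CDI), THF, rt; then 4, MgCl2, Et3N, THF, rt → 40 °C; 1 M HCl
Reagents that add atoms: none
Why: Masamune–Brooks homologation: the acyl imidazolide acylates the magnesium enolate of the malonate half ester, and the acylmalonate loses CO2 to give the β-keto ester. The conditions are close to neutral, so C10 is safe.

Step 4
Reactants: 7 1-tert-butyl 6-methyl (2S)-2-methyl-4-oxohexanedioate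
Product: 8 1-tert-butyl 6-methyl (2S,4R)-4-hydroxy-2-methylhexanedioate
Conditions: H2 (50 atm), RuCl2[(R)-BINAP] (0.5 mol %), MeOH, 40 °C
Reagents that add atoms: none
Why: Noyori asymmetric hydrogenation of a β-keto ester through the ester-chelated ruthenium hydride; the (R)-BINAP catalyst should give the (R)-carbinol (C8) under catalyst control, the remote C10 centre having no say. The hindered tert-butyl ester keeps the new γ-hydroxyl from lactonising.

Step 5
Reactants: 8 1-tert-butyl 6-methyl (2S,4R)-4-hydroxy-2-methylhexanedioate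
Product: 11 (2S,4R)-4-[(tert-butyldimethylsilyl)oxy]-6-methoxy-2-methyl-6-oxohexanoic acid, via silyl ether 9 (not isolated), via silyl ester 10 (not isolated)
Conditions: t-BuMe2SiOTf (3 equiv), 2,6-lutidine, CH2Cl2, 0 °C → rt; then K2CO3, MeOH/H2O, 0 °C; pH 4 work-up
Reagents that add atoms: tert-butyldimethylsilyl trifluoromethanesulfonate, CC(C)(C)[Si](C)(C)OS(=O)(=O)C(F)(F)F
Why: The silyl triflate silylates the C8 hydroxyl and then converts the tert-butyl ester into the silyl ester with loss of isobutene (silyl triflate cleavage of tert-butyl esters); carbonate in methanol cleaves only the silyl ester. The methyl ester and the secondary silyl ether should survive.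

Step 6
Reactants: 11 (2S,4R)-4-[(tert-butyldimethylsilyl)oxy]-6-methoxy-2-methyl-6-oxohexanoic acid
Product: 13 methyl (3R,5S)-3-[(tert-butyldimethylsilyl)oxy]-6-[methoxy(methyl)amino]-5-methyl-6-oxohexanoate, via acyl imidazolide 12 (not isolated)
Conditions: CDI, CH2Cl2, rt; then MeNH(OMe)·HCl, rt
Reagents that add atoms: N,O-dimethylhydroxylamine hydrochloride, CNOC.Cl
Why: Weinreb amide formation through the acyl imidazolide; no strong base is present, so C10 next to the activated acyl group is kept, and the silyl ether blocks γ-lactonisation.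

Step 7
Reactants: 13 methyl (3R,5S)-3-[(tert-butyldimethylsilyl)oxy]-6-[methoxy(methyl)amino]-5-methyl-6-oxohexanoate; 14 ethynyltrimethylsilane
Product: 16 methyl (3R,5S)-3-[(tert-butyldimethylsilyl)oxy]-5-methyl-6-oxo-8-(trimethylsilyl)oct-7-ynoate, via lithium acetylide 15 (not isolated)
Conditions: 14, n-BuLi, THF, −78 °C; then 13, −78 → −40 °C; aq. NH4Cl at −40 °C
Reagents that add atoms: none
Why: Weinreb ketone synthesis: the lithium acetylide adds once to the N-methoxy-N-methylamide and the chelated adduct holds until work-up. At low temperature the amide should react well ahead of the methyl ester.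

Step 8
Reactants: 16 methyl (3R,5S)-3-[(tert-butyldimethylsilyl)oxy]-5-methyl-6-oxo-8-(trimethylsilyl)oct-7-ynoate
Product: 17 methyl (3R,5S,6S)-3-[(tert-butyldimethylsilyl)oxy]-6-hydroxy-5-methyl-8-(trimethylsilyl)oct-7-ynoate
Conditions: Ru[(S,S)-TsDPEN](p-cymene) (2 mol %), i-PrOH, rt
Reagents that add atoms: none
Why: Noyori–Ikariya transfer hydrogenation of an alkynyl ketone; the catalyst treats the alkynyl group as it does an aryl group, so the (S,S)-catalyst should give the (S)-carbinol at C1 whatever the adjacent C10 centre prefers. This places the C1 oxygen anti to the C10 methyl, which in the later lactone means the C5=C6 unit trans to the C8 silyloxy group.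

Step 9
Reactants: 17 methyl (3R,5S,6S)-3-[(tert-butyldimethylsilyl)oxy]-6-hydroxy-5-methyl-8-(trimethylsilyl)oct-7-ynoate
Product: 18 (3R,5S,6S)-3-[(tert-butyldimethylsilyl)oxy]-6-hydroxy-5-methyloct-7-ynoic acid
Conditions: LiOH·H2O, THF/MeOH/H2O, 0 °C → rt; then 1 M HCl to pH 3
Reagents that add atoms: lithium hydroxide, [Li+].[OH-]
Why: Hydroxide hydrolyses the methyl ester and removes the alkynyl silyl group in one operation; saponification of a β-silyloxy ester under these conditions is normally faster than β-elimination.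

Step 10
Reactants: 18 (3R,5S,6S)-3-[(tert-butyldimethylsilyl)oxy]-6-hydroxy-5-methyloct-7-ynoic acid
Product: 20 (4R,6S,7S)-4-[(tert-butyldimethylsilyl)oxy]-7-ethynyl-6-methyloxepan-2-one, via mixed anhydride 19 (not isolated)
Conditions: 2-methyl-6-nitrobenzoic anhydride, DMAP, CH2Cl2 (2 mM, slow addition of 18), rt
Reagents that add atoms: none
Why: Shiina lactonisation through the mixed anhydride and DMAP acyl transfer; high dilution favours the seven-membered lactone over the diolide. The acid is activated and the C1–O bond is kept, so no stereocentre changes.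

Step 11
Reactants: 20 (4R,6S,7S)-4-[(tert-butyldimethylsilyl)oxy]-7-ethynyl-6-methyloxepan-2-one
Product: 21 (4R,6S,7S)-4-[(tert-butyldimethylsilyl)oxy]-6-methyl-7-[(E)-2-(4,4,5,5-tetramethyl-1,3,2-dioxaborolan-2-yl)ethenyl]oxepan-2-one
Conditions: pinacolborane, Cp2ZrHCl (10 mol %), Et3N (10 mol %), CH2Cl2, rt → 40 °C
Reagents that add atoms: pinacolborane, CC1(C)OBOC1(C)C
Why: Zirconium-catalysed hydroboration of a terminal alkyne with pinacolborane: syn addition with boron on the terminal carbon gives the (E)-alkenylboronate. The lactone is inert to pinacolborane.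

Step 12
Reactants: 21 (4R,6S,7S)-4-[(tert-butyldimethylsilyl)oxy]-6-methyl-7-[(E)-2-(4,4,5,5-tetramethyl-1,3,2-dioxaborolan-2-yl)ethenyl]oxepan-2-one; 22 4-methoxybenzyl alcohol
Product: 23 (4R,6S,7S)-4-[(tert-butyldimethylsilyl)oxy]-7-[(E)-2-[(4-methoxybenzyl)oxy]ethenyl]-6-methyloxepan-2-one
Conditions: Cu(OAc)2 (2 equiv), Et3N (4 equiv), 4 Å molecular sieves, 22 (excess)/CH2Cl2, air, rt
Reagents that add atoms: none
Why: Chan–Lam–Evans oxidative C–O coupling of an alkenylboronate with an alcohol, mediated by Cu(OAc)2; transmetalation and reductive elimination at copper go with retention, so the (E)-geometry passes into the enol ether. The medium is basic, which suits the acid-labile 3-alkoxyallyl ester.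

Step 13
Reactants: 23 (4R,6S,7S)-4-[(tert-butyldimethylsilyl)oxy]-7-[(E)-2-[(4-methoxybenzyl)oxy]ethenyl]-6-methyloxepan-2-one
Product: 26 (1S,2S,5S,7R)-7-[(tert-butyldimethylsilyl)oxy]-2-[(4-methoxybenzyl)oxy]-5-methylcyclohept-3-ene-1-carboxylic acid, via silyl ketene acetal 24 (not isolated), via silyl ester 25 (not isolated)
Conditions: LiN(i-Pr)2, Me3SiCl/Et3N (premixed), THF, −100 → −78 °C; then rt → 60 °C; aq. K2CO3, then pH 4 buffer
Reagents that add atoms: none
Why: LiN(i-Pr)2 with Me3SiCl already present turns lactone 23 at −100 °C into the cyclic silyl ketene acetal 24, the internal quench leaving the β-silyloxy enolate no time to eliminate. On warming, 24 undergoes a concerted [3,3]-sigmatropic shift along C7=C11–O–C1–C5=C6: C1–O breaks, C6–C7 forms and the double bond moves to C1=C5, giving silyl ester 25, which the aqueous work-up hydrolyses to acid 26. The closest known reaction type is the Ireland–Claisen (ester-enolate Claisen) rearrangement of lactones bearing an alkenyl group on the carbinol carbon, which gives cycloalkenecarboxylic acids, and of glycal esters, which contain the same 3-alkoxyallyl ester unit. The cycloheptene ring (C7, C8, C9, C10, C1, C5, C6) is closed by ring transposition within this pericyclic step: the C8–C9–C10 tether of the lactone becomes part of the carbocycle, and because it ties C7 to C1 the six reacting atoms can only adopt a boat-like geometry, which also makes the new alkene cis. C7 is controlled by C1: the vinyl group reaches C7 only on the lactone face on which it stands, trans to the C8 silyloxy group, so C11 ends cis to the C8 oxygen. C6 is controlled by the (E)-geometry of the enol ether, which in the boat places the C6 oxygen cis to C11. The step needs the all-cis C6/C7/C8 array and retention of the C8 oxygen; the C1 configuration from step 8, the alkene geometry from steps 11 and 12, the outward position of the silyloxy group in the transition state and the ring constraint secure this, and the 6-alkoxy group should speed the shift.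

Step 14
Reactants: 26 (1S,2S,5S,7R)-7-[(tert-butyldimethylsilyl)oxy]-2-[(4-methoxybenzyl)oxy]-5-methylcyclohept-3-ene-1-carboxylic acid
Product: 27 methyl (1S,2S,5S,7R)-7-[(tert-butyldimethylsilyl)oxy]-2-[(4-methoxybenzyl)oxy]-5-methylcyclohept-3-ene-1-carboxylate
Conditions: Me3SiCHN2, toluene/MeOH, 0 °C
Reagents that add atoms: (trimethylsilyl)diazomethane, C[Si](C)(C)C=[N+]=[N-]
Why: O-Methylation of the acid by the diazoalkane in methanol; the conditions are neutral, so the β-oxygens on C6 and C8 are not eliminated.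

Step 15
Reactants: 27 methyl (1S,2S,5S,7R)-7-[(tert-butyldimethylsilyl)oxy]-2-[(4-methoxybenzyl)oxy]-5-methylcyclohept-3-ene-1-carboxylate
Product: 29 2-[(1S,2S,5S,7R)-7-[(tert-butyldimethylsilyl)oxy]-2-[(4-methoxybenzyl)oxy]-5-methylcyclohept-3-en-1-yl]propan-2-ol, via methyl ketone 28 (not isolated)
Conditions: MeLi, CeCl3, THF, −78 → 0 °C; aq. NH4Cl
Reagents that add atoms: methyllithium, [Li]C
Why: Double addition of the organocerium reagent to the ester through methyl ketone 28; its low basicity should suppress enolisation and β-elimination of the C6 and C8 oxygens in this hindered ester.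

Step 16
Reactants: 29 2-[(1S,2S,5S,7R)-7-[(tert-butyldimethylsilyl)oxy]-2-[(4-methoxybenzyl)oxy]-5-methylcyclohept-3-en-1-yl]propan-2-ol
Product: 30 2-[(1S,2S,5S,7R)-7-[(tert-butyldimethylsilyl)oxy]-2-[(4-methoxybenzyl)oxy]-5-methylcyclohept-3-en-1-yl]propan-2-yl acetate
Conditions: Ac2O, DMAP, Et3N, CH2Cl2, 40 °C
Reagents that add atoms: acetic anhydride, CC(=O)OC(C)=O
Why: DMAP-catalysed acetylation of the tertiary alcohol; it is the only free hydroxyl, and it must be capped before the acid chloride of the next step.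

Step 17
Reactants: 30 2-[(1S,2S,5S,7R)-7-[(tert-butyldimethylsilyl)oxy]-2-[(4-methoxybenzyl)oxy]-5-methylcyclohept-3-en-1-yl]propan-2-yl acetate
Product: 31 2-[(1βH,7βH)-4β-[(tert-butyldimethylsilyl)oxy]-9,9-dichloro-6β-[(4-methoxybenzyl)oxy]-2β-methyl-8-oxobicyclo[5.2.0]nonan-5β-yl]propan-2-yl acetate (bicycle C1 and C7 are guaiane C1 and C5; the carbonyl is on guaiane C5, the CCl2 carbon on guaiane C1)
Conditions: Cl3CCOCl, Zn–Cu couple, POCl3, Et2O, rt
Reagents that add atoms: trichloroacetyl chloride, ClC(Cl)(Cl)C(Cl)=O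
Why: [2+2] cycloaddition of dichloroketene, made in the flask by zinc dechlorination (POCl3 binds the ZnCl2), to the cis-alkene. The ketene carbonyl carbon should bond to C5, because the developing positive charge is better placed on C1, away from the electron-withdrawing C6 oxygen. Addition on the α face, opposite the four β substituents, gives the cis-fused cyclobutanone; the two new centres are lost later.

Step 18
Reactants: 31 dichlorocyclobutanone of step 17
Product: 32 (1βH,5βH,7αH,10αH)-11-acetoxy-8β-[(tert-butyldimethylsilyl)oxy]-2,2-dichloro-6β-[(4-methoxybenzyl)oxy]guaian-3-one, both C4 epimers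
Conditions: CH3CHN2 (fresh ethereal solution), Et2O/MeOH, 0 °C
Reagents that add atoms: diazoethane, CC=[N+]=[N-]
Why: Diazoalkane ring expansion of an α,α-dichlorocyclobutanone: the diazoalkane adds to the activated carbonyl and the non-chlorinated carbon C5 migrates with loss of N2, inserting C4 with its methyl group between C3 and C5. The C4 configuration does not matter.

Step 19
Reactants: 32 dichlorocyclopentanone of step 18
Product: 33 (1βH,5βH,7αH,10αH)-11-acetoxy-8β-[(tert-butyldimethylsilyl)oxy]-6β-[(4-methoxybenzyl)oxy]guaian-3-one, both C4 epimers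
Conditions: Zn, AcOH, rt
Reagents that add atoms: none
Why: Reductive removal of both α-chlorine atoms by zinc in acetic acid through the zinc enolate; the ethers, the silyl ether and the acetate are stable to it.

Step 20
Reactants: 33 cyclopentanone of step 19
Product: 35 (1βH,7αH,10αH)-11-acetoxy-8β-[(tert-butyldimethylsilyl)oxy]-6β-[(4-methoxybenzyl)oxy]guai-4-en-3-one, via silyl enol ether 34 (not isolated)
Conditions: Me3SiCl, NaI, Et3N, MeCN, rt; then Pd(OAc)2, MeCN, rt
Reagents that add atoms: none
Why: Ito–Saegusa oxidation: the thermodynamic, more substituted (C3=C4) silyl enol ether is converted by Pd(OAc)2 into the oxa-π-allyl palladium species, and β-hydride elimination of H5 gives the tetrasubstituted C4=C5 enone. The C4 and C5 centres disappear.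

Step 21
Reactants: 35 enone of step 20
Product: 37 (7αH,10αH)-11-acetoxy-8β-[(tert-butyldimethylsilyl)oxy]-1α-hydroxy-6β-[(4-methoxybenzyl)oxy]guai-4-en-3-one, via silyl dienol ether 36 (not isolated)
Conditions: Me3SiOTf, Et3N, CH2Cl2, 0 °C → rt; then dimethyldioxirane, acetone, −78 → −40 °C; aq. NaHCO3
Reagents that add atoms: dimethyldioxirane, CC1(C)OO1
Why: Vinylogous Rubottom oxidation: soft enolisation gives a silyloxycyclopentadiene that settles by [1,5]-hydrogen shifts on the fully substituted isomer 36 (C3=C4, C5=C1), and the dioxirane attacks its γ-carbon C1, as in the γ-hydroxylation of steroidal dienol ethers. C1 is planar in 36, and the oxidant should come from the α face, opposite the C10 methyl and the C6, C7 and C8 substituents, which sets the C1 hydroxyl α.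

Step 22
Reactants: 37 hydroxy enone of step 21
Product: 38 (7αH,10αH)-11-acetoxy-1α,8β-dihydroxy-6β-[(4-methoxybenzyl)oxy]guai-4-en-3-one
Conditions: HF·pyridine, pyridine, THF, 0 °C → rt
Reagents that add atoms: none
Why: Fluoride cleavage of the secondary silyl ether under buffered, weakly acidic conditions, which avoid base-induced migration of the tertiary acetate to the freed C8 hydroxyl and retro-aldol opening of the β-hydroxy ketone.

Step 23
Reactants: 38 diol of step 22; 39 angelic acid, (Z)-2-methylbut-2-enoic acid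
Product: 41 (7αH,10αH)-11-acetoxy-1α-hydroxy-6β-[(4-methoxybenzyl)oxy]-3-oxoguai-4-en-8β-yl (Z)-2-methylbut-2-enoate, via mixed anhydride 40 (not isolated)
Conditions: 39, 2,4,6-Cl3C6H2COCl, Et3N, toluene, rt; then 38, 80 °C
Reagents that add atoms: none
Why: Yamaguchi esterification: the acid is activated as its mixed 2,4,6-trichlorobenzoic anhydride and acylates the secondary C8 hydroxyl without DMAP, a protocol known to keep the (Z)-geometry of angelates. The tertiary C1 hydroxyl is too hindered to react.

Step 24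
Reactants: 41 angelate of step 23
Product: 42 (1R,6R,7S,8R,10S)-11-acetoxy-1,6-dihydroxy-3-oxoguai-4-en-8-yl (Z)-2-methylbut-2-enoate (1α,6β-dihydroxy, 8β-angeloyloxy)
Conditions: DDQ, CH2Cl2/pH 7 buffer, 0 °C → rt
Reagents that add atoms: none
Why: Oxidative cleavage of the 4-methoxybenzyl ether by DDQ in wet, buffered dichloromethane (hydride abstraction, then hydrolysis of the hemiacetal); the neutral medium should leave the angelate, the acetate and the tertiary carbinol in place and allow no acyl migration.

## Compound list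

1 | (2S)-4-methoxy-2-methyl-4-oxobutanoic acid | C[C@@H](CC(=O)OC)C(=O)O | starting material
2 | 1-tert-butyl 4-methyl (2S)-2-methylbutanedioate | C[C@@H](CC(=O)OC)C(=O)OC(C)(C)C | intermediate
3 | (3S)-4-tert-butoxy-3-methyl-4-oxobutanoic acid | C[C@@H](CC(=O)O)C(=O)OC(C)(C)C | intermediate
4 | potassium methyl malonate | COC(=O)CC(=O)[O-].[K+] | starting material
5 | tert-butyl (2S)-4-(imidazol-1-yl)-2-methyl-4-oxobutanoate (acyl imidazolide) | C[C@@H](CC(=O)n1ccnc1)C(=O)OC(C)(C)C | intermediate
6 | (5S)-6-tert-butoxy-2-(methoxycarbonyl)-5-methyl-3,6-dioxohexanoic acid (acylmalonate, present as magnesium chelate) | C[C@@H](CC(=O)C(C(=O)O)C(=O)OC)C(=O)OC(C)(C)C | intermediate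
7 | 1-tert-butyl 6-methyl (2S)-2-methyl-4-oxohexanedioate | C[C@@H](CC(=O)CC(=O)OC)C(=O)OC(C)(C)C | intermediate
8 | 1-tert-butyl 6-methyl (2S,4R)-4-hydroxy-2-methylhexanedioate | C[C@@H](C[C@@H](O)CC(=O)OC)C(=O)OC(C)(C)C | intermediate
9 | 1-tert-butyl 6-methyl (2S,4R)-4-[(tert-butyldimethylsilyl)oxy]-2-methylhexanedioate | C[C@@H](C[C@@H](O[Si](C)(C)C(C)(C)C)CC(=O)OC)C(=O)OC(C)(C)C | intermediate
10 | 1-(tert-butyldimethylsilyl) 6-methyl (2S,4R)-4-[(tert-butyldimethylsilyl)oxy]-2-methylhexanedioate | C[C@@H](C[C@@H](O[Si](C)(C)C(C)(C)C)CC(=O)OC)C(=O)O[Si](C)(C)C(C)(C)C | intermediate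
11 | (2S,4R)-4-[(tert-butyldimethylsilyl)oxy]-6-methoxy-2-methyl-6-oxohexanoic acid | C[C@@H](C[C@@H](O[Si](C)(C)C(C)(C)C)CC(=O)OC)C(=O)O | intermediate
12 | methyl (3R,5S)-3-[(tert-butyldimethylsilyl)oxy]-6-(imidazol-1-yl)-5-methyl-6-oxohexanoate | C[C@@H](C[C@@H](O[Si](C)(C)C(C)(C)C)CC(=O)OC)C(=O)n1ccnc1 | intermediate
13 | methyl (3R,5S)-3-[(tert-butyldimethylsilyl)oxy]-6-[methoxy(methyl)amino]-5-methyl-6-oxohexanoate | C[C@@H](C[C@@H](O[Si](C)(C)C(C)(C)C)CC(=O)OC)C(=O)N(C)OC | intermediate
14 | ethynyltrimethylsilane | C#C[Si](C)(C)C | starting material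
15 | lithium (trimethylsilyl)acetylide | [Li]C#C[Si](C)(C)C | intermediate
16 | methyl (3R,5S)-3-[(tert-butyldimethylsilyl)oxy]-5-methyl-6-oxo-8-(trimethylsilyl)oct-7-ynoate | C[C@@H](C[C@@H](O[Si](C)(C)C(C)(C)C)CC(=O)OC)C(=O)C#C[Si](C)(C)C | intermediate
17 | methyl (3R,5S,6S)-3-[(tert-butyldimethylsilyl)oxy]-6-hydroxy-5-methyl-8-(trimethylsilyl)oct-7-ynoate | C[C@@H](C[C@@H](O[Si](C)(C)C(C)(C)C)CC(=O)OC)[C@H](O)C#C[Si](C)(C)C | intermediate
18 | (3R,5S,6S)-3-[(tert-butyldimethylsilyl)oxy]-6-hydroxy-5-methyloct-7-ynoic acid | C[C@@H](C[C@@H](O[Si](C)(C)C(C)(C)C)CC(=O)O)[C@H](O)C#C | intermediate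
19 | mixed anhydride of 18 with 2-methyl-6-nitrobenzoic acid | C[C@@H](C[C@@H](O[Si](C)(C)C(C)(C)C)CC(=O)OC(=O)c1c(C)cccc1[N+](=O)[O-])[C@H](O)C#C | intermediate
20 | (4R,6S,7S)-4-[(tert-butyldimethylsilyl)oxy]-7-ethynyl-6-methyloxepan-2-one | O=C1C[C@H](O[Si](C)(C)C(C)(C)C)C[C@H](C)[C@@H](C#C)O1 | intermediate
21 | (4R,6S,7S)-4-[(tert-butyldimethylsilyl)oxy]-6-methyl-7-[(E)-2-(4,4,5,5-tetramethyl-1,3,2-dioxaborolan-2-yl)ethenyl]oxepan-2-one | O=C1C[C@H](O[Si](C)(C)C(C)(C)C)C[C@H](C)[C@@H](/C=C/B2OC(C)(C)C(C)(C)O2)O1 | intermediate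
22 | 4-methoxybenzyl alcohol | COc1ccc(CO)cc1 | starting material
23 | (4R,6S,7S)-4-[(tert-butyldimethylsilyl)oxy]-7-[(E)-2-[(4-methoxybenzyl)oxy]ethenyl]-6-methyloxepan-2-one (key-step precursor) | O=C1C[C@H](O[Si](C)(C)C(C)(C)C)C[C@H](C)[C@@H](/C=C/OCc2ccc(OC)cc2)O1 | intermediate
24 | (4R,6S,7S)-4-[(tert-butyldimethylsilyl)oxy]-7-[(E)-2-[(4-methoxybenzyl)oxy]ethenyl]-6-methyl-2-[(trimethylsilyl)oxy]-4,5,6,7-tetrahydrooxepine (silyl ketene acetal) | C[Si](C)(C)OC1=C[C@H](O[Si](C)(C)C(C)(C)C)C[C@H](C)[C@@H](/C=C/OCc2ccc(OC)cc2)O1 | intermediate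
25 | trimethylsilyl (1S,2S,5S,7R)-7-[(tert-butyldimethylsilyl)oxy]-2-[(4-methoxybenzyl)oxy]-5-methylcyclohept-3-ene-1-carboxylate | CC(C)(C)[Si](C)(C)O[C@@H]1C[C@H](C)C=C[C@H](OCc2ccc(OC)cc2)[C@@H]1C(=O)O[Si](C)(C)C | intermediate
26 | (1S,2S,5S,7R)-7-[(tert-butyldimethylsilyl)oxy]-2-[(4-methoxybenzyl)oxy]-5-methylcyclohept-3-ene-1-carboxylic acid (key-step product) | CC(C)(C)[Si](C)(C)O[C@@H]1C[C@H](C)C=C[C@H](OCc2ccc(OC)cc2)[C@@H]1C(=O)O | intermediate
27 | methyl (1S,2S,5S,7R)-7-[(tert-butyldimethylsilyl)oxy]-2-[(4-methoxybenzyl)oxy]-5-methylcyclohept-3-ene-1-carboxylate | CC(C)(C)[Si](C)(C)O[C@@H]1C[C@H](C)C=C[C@H](OCc2ccc(OC)cc2)[C@@H]1C(=O)OC | intermediate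
28 | 1-[(1S,2S,5S,7R)-7-[(tert-butyldimethylsilyl)oxy]-2-[(4-methoxybenzyl)oxy]-5-methylcyclohept-3-en-1-yl]ethan-1-one | CC(C)(C)[Si](C)(C)O[C@@H]1C[C@H](C)C=C[C@H](OCc2ccc(OC)cc2)[C@@H]1C(C)=O | intermediate
29 | 2-[(1S,2S,5S,7R)-7-[(tert-butyldimethylsilyl)oxy]-2-[(4-methoxybenzyl)oxy]-5-methylcyclohept-3-en-1-yl]propan-2-ol | CC(C)(C)[Si](C)(C)O[C@@H]1C[C@H](C)C=C[C@H](OCc2ccc(OC)cc2)[C@@H]1C(C)(C)O | intermediate
30 | 2-[(1S,2S,5S,7R)-7-[(tert-butyldimethylsilyl)oxy]-2-[(4-methoxybenzyl)oxy]-5-methylcyclohept-3-en-1-yl]propan-2-yl acetate | CC(C)(C)[Si](C)(C)O[C@@H]1C[C@H](C)C=C[C@H](OCc2ccc(OC)cc2)[C@@H]1C(C)(C)OC(C)=O | intermediate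
31 | 2-[(1βH,7βH)-4β-[(tert-butyldimethylsilyl)oxy]-9,9-dichloro-6β-[(4-methoxybenzyl)oxy]-2β-methyl-8-oxobicyclo[5.2.0]nonan-5β-yl]propan-2-yl acetate (cis-fused cyclobutanone on guaiane C1/C5) | CC(C)(C)[Si](C)(C)O[C@@H]1C[C@H](C)[C@H]2C(Cl)(Cl)C(=O)[C@H]2[C@H](OCc3ccc(OC)cc3)[C@@H]1C(C)(C)OC(C)=O | intermediate
32 | (1βH,5βH,7αH,10αH)-11-acetoxy-8β-[(tert-butyldimethylsilyl)oxy]-2,2-dichloro-6β-[(4-methoxybenzyl)oxy]guaian-3-one, both C4 epimers | CC(C)(C)[Si](C)(C)O[C@@H]1C[C@H](C)[C@H]2C(Cl)(Cl)C(=O)C(C)[C@H]2[C@H](OCc3ccc(OC)cc3)[C@@H]1C(C)(C)OC(C)=O | intermediate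
33 | (1βH,5βH,7αH,10αH)-11-acetoxy-8β-[(tert-butyldimethylsilyl)oxy]-6β-[(4-methoxybenzyl)oxy]guaian-3-one, both C4 epimers | CC(C)(C)[Si](C)(C)O[C@@H]1C[C@H](C)[C@H]2CC(=O)C(C)[C@H]2[C@H](OCc3ccc(OC)cc3)[C@@H]1C(C)(C)OC(C)=O | intermediate
34 | (1βH,5βH,7αH,10αH)-11-acetoxy-8β-[(tert-butyldimethylsilyl)oxy]-6β-[(4-methoxybenzyl)oxy]-3-[(trimethylsilyl)oxy]guai-3-ene | CC(C)(C)[Si](C)(C)O[C@@H]1C[C@H](C)[C@H]2CC(O[Si](C)(C)C)=C(C)[C@H]2[C@H](OCc3ccc(OC)cc3)[C@@H]1C(C)(C)OC(C)=O | intermediate
35 | (1βH,7αH,10αH)-11-acetoxy-8β-[(tert-butyldimethylsilyl)oxy]-6β-[(4-methoxybenzyl)oxy]guai-4-en-3-one | CC(C)(C)[Si](C)(C)O[C@@H]1C[C@H](C)[C@H]2CC(=O)C(C)=C2[C@H](OCc3ccc(OC)cc3)[C@@H]1C(C)(C)OC(C)=O | intermediate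
36 | (7αH,10αH)-11-acetoxy-8β-[(tert-butyldimethylsilyl)oxy]-6β-[(4-methoxybenzyl)oxy]-3-[(trimethylsilyl)oxy]guaia-1(5),3-diene | CC(C)(C)[Si](C)(C)O[C@@H]1C[C@H](C)C2=C(C(C)=C(O[Si](C)(C)C)C2)[C@H](OCc3ccc(OC)cc3)[C@@H]1C(C)(C)OC(C)=O | intermediate
37 | (7αH,10αH)-11-acetoxy-8β-[(tert-butyldimethylsilyl)oxy]-1α-hydroxy-6β-[(4-methoxybenzyl)oxy]guai-4-en-3-one | CC(C)(C)[Si](C)(C)O[C@@H]1C[C@H](C)[C@]2(O)CC(=O)C(C)=C2[C@H](OCc3ccc(OC)cc3)[C@@H]1C(C)(C)OC(C)=O | intermediate
38 | (7αH,10αH)-11-acetoxy-1α,8β-dihydroxy-6β-[(4-methoxybenzyl)oxy]guai-4-en-3-one | O[C@@H]1C[C@H](C)[C@]2(O)CC(=O)C(C)=C2[C@H](OCc3ccc(OC)cc3)[C@@H]1C(C)(C)OC(C)=O | intermediate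
39 | angelic acid, (Z)-2-methylbut-2-enoic acid | C/C=C(/C)C(=O)O | starting material
40 | (Z)-2-methylbut-2-enoic 2,4,6-trichlorobenzoic anhydride | C/C=C(/C)C(=O)OC(=O)c1c(Cl)cc(Cl)cc1Cl | intermediate
41 | (7αH,10αH)-11-acetoxy-1α-hydroxy-6β-[(4-methoxybenzyl)oxy]-3-oxoguai-4-en-8β-yl (Z)-2-methylbut-2-enoate | C/C=C(/C)C(=O)O[C@@H]1C[C@H](C)[C@]2(O)CC(=O)C(C)=C2[C@H](OCc3ccc(OC)cc3)[C@@H]1C(C)(C)OC(C)=O | intermediate
42 | (1R,6R,7S,8R,10S)-11-acetoxy-1,6-dihydroxy-3-oxoguai-4-en-8-yl (Z)-2-methylbut-2-enoate, CNP0273287.1 | C/C=C(/C)C(=O)O[C@@H]1C[C@H](C)[C@]2(O)CC(=O)C(C)=C2[C@H](O)[C@@H]1C(C)(C)OC(C)=O | target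

## Step count and least certain steps

Total: 24 steps. Longest linear sequence: 24 steps, from 1 to 42 (4, 14, 22 and 39 enter as bought compounds).

**Step 13 (key step).** The lithium enolate of 23 may expel the C8 silyloxy group by β-elimination before it is silylated. Alternatively the ketene acetal 24 may ionise at the alkoxy-stabilised allylic C1–O bond instead of rearranging, because the boat-like transition state is strained. The fallback is the dianion form of the ester-enolate Claisen rearrangement, in which the C8 oxygen is an alkoxide and cannot leave. It sets out from 23: Bu4NF buffered with AcOH removes the silyl group to give the C8-hydroxy lactone F1. Two equivalents of LiN(i-Pr)2 form the alkoxide-enolate, Me3SiCl silylates both oxygens, and warming followed by aqueous work-up gives the hydroxy acid F2. Silylation of F2 as in step 5 (silyl triflate, then carbonate) comes back to the route at 26.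

**Step 17.** The ketene may acylate the allylic C6 ether oxygen and then undergo a [3,3] shift (ketene-Claisen pathway). The cycloaddition may also be slow at an alkene flanked on both sides, or the regioselectivity may be eroded. The fallback replaces the ether by a silyl ether, whose oxygen is a poor nucleophile and which withdraws electrons in the same sense. It sets out from 30:
- DDQ gives the allylic alcohol F3, and t-BuPh2SiCl with imidazole gives the silyl ether F4.
- The operations of steps 17 to 21 then give the cyclobutanone F5, the dichlorocyclopentanone F6, the cyclopentanone F7, the enone F8 and the hydroxy enone F9.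
- Brief HF·pyridine treatment removes the more labile tert-butyldimethylsilyl group to give the C8 alcohol F10, and the esterification of step 23 gives the angelate F11.
- Prolonged HF·pyridine treatment removes the tert-butyldiphenylsilyl group and comes back to the route at 42.

**Step 21.** Oxygen may be transferred to C4 instead of C1, the dienol ether may not settle on isomer 36, or attack may occur partly on the β face. The fallback is deconjugation, epoxidation and elimination. It sets out from 35: KOt-Bu followed by kinetic protonation with AcOH gives the β,γ-enone F12. Peracid epoxidation of its tetrasubstituted C1=C5 bond from the α face gives the epoxy ketone F13. Et3N opens F13 by β-elimination from C4 and comes back to the route at 37.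

**Step 12.** Protodeboronation or oxidative homocoupling of 21 may outrun C–O bond formation, or the excess alcohol may open the lactone. The fallback is a copper-catalysed vinylation of the alcohol with a vinyl halide. It sets out from 20: hydrozirconation with Cp2ZrHCl and iodinolysis give the (E)-vinyl iodide F14. Coupling of F14 with 22 under CuI (copper monoiodide), 3,4,7,8-tetramethyl-1,10-phenanthroline and Cs2CO3 in toluene proceeds with retention and comes back to the route at 23.

**Step 5.** When the silyl triflate activates the tert-butyl ester, the C8 oxygen may close the γ-lactone with loss of its silyl group. The fallback accepts the lactone. It sets out from 8: CF3CO2H cleaves the tert-butyl ester and gives the γ-lactone F15. Me2AlN(OMe)Me, from AlMe3 and the amine hydrochloride, opens the lactone (more reactive than the methyl ester) to the hydroxy amide F16. Immediate silylation with t-BuMe2SiCl and imidazole comes back to the route at 13.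

## Further compounds

F1 | step 13 | (4R,6S,7S)-4-hydroxy-7-[(E)-2-[(4-methoxybenzyl)oxy]ethenyl]-6-methyloxepan-2-one | O=C1C[C@H](O)C[C@H](C)[C@@H](/C=C/OCc2ccc(OC)cc2)O1
F2 | step 13 | 7-hydroxy-2-[(4-methoxybenzyl)oxy]-5-methylcyclohept-3-ene-1-carboxylic acid, all four substituents cis (26 without its silyl group) | O[C@@H]1C[C@H](C)C=C[C@H](OCc2ccc(OC)cc2)[C@@H]1C(=O)O
F3 | step 17 | allylic alcohol, 30 with a free C6 hydroxyl | CC(C)(C)[Si](C)(C)O[C@@H]1C[C@H](C)C=C[C@H](O)[C@@H]1C(C)(C)OC(C)=O
F4 | step 17 | 30 with a tert-butyldiphenylsilyl ether at C6 | CC(C)(C)[Si](C)(C)O[C@@H]1C[C@H](C)C=C[C@H](O[Si](c2ccccc2)(c2ccccc2)C(C)(C)C)[C@@H]1C(C)(C)OC(C)=O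
F5 | step 17 | cis-fused dichlorocyclobutanone, 31 with a tert-butyldiphenylsilyl ether at C6 | CC(C)(C)[Si](C)(C)O[C@@H]1C[C@H](C)[C@H]2C(Cl)(Cl)C(=O)[C@H]2[C@H](O[Si](c3ccccc3)(c3ccccc3)C(C)(C)C)[C@@H]1C(C)(C)OC(C)=O
F6 | step 17 | 2,2-dichloroguaian-3-one, 32 with a tert-butyldiphenylsilyl ether at C6 | CC(C)(C)[Si](C)(C)O[C@@H]1C[C@H](C)[C@H]2C(Cl)(Cl)C(=O)C(C)[C@H]2[C@H](O[Si](c3ccccc3)(c3ccccc3)C(C)(C)C)[C@@H]1C(C)(C)OC(C)=O
F7 | step 17 | guaian-3-one, 33 with a tert-butyldiphenylsilyl ether at C6 | CC(C)(C)[Si](C)(C)O[C@@H]1C[C@H](C)[C@H]2CC(=O)C(C)[C@H]2[C@H](O[Si](c3ccccc3)(c3ccccc3)C(C)(C)C)[C@@H]1C(C)(C)OC(C)=O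
F8 | step 17 | guai-4-en-3-one, 35 with a tert-butyldiphenylsilyl ether at C6 | CC(C)(C)[Si](C)(C)O[C@@H]1C[C@H](C)[C@H]2CC(=O)C(C)=C2[C@H](O[Si](c3ccccc3)(c3ccccc3)C(C)(C)C)[C@@H]1C(C)(C)OC(C)=O
F9 | step 17 | 1α-hydroxyguai-4-en-3-one, 37 with a tert-butyldiphenylsilyl ether at C6 | CC(C)(C)[Si](C)(C)O[C@@H]1C[C@H](C)[C@]2(O)CC(=O)C(C)=C2[C@H](O[Si](c3ccccc3)(c3ccccc3)C(C)(C)C)[C@@H]1C(C)(C)OC(C)=O
F10 | step 17 | 1α,8β-diol, 38 with a tert-butyldiphenylsilyl ether at C6 | O[C@@H]1C[C@H](C)[C@]2(O)CC(=O)C(C)=C2[C@H](O[Si](c3ccccc3)(c3ccccc3)C(C)(C)C)[C@@H]1C(C)(C)OC(C)=O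
F11 | step 17 | 8β-angelate, 41 with a tert-butyldiphenylsilyl ether at C6 | C/C=C(/C)C(=O)O[C@@H]1C[C@H](C)[C@]2(O)CC(=O)C(C)=C2[C@H](O[Si](c3ccccc3)(c3ccccc3)C(C)(C)C)[C@@H]1C(C)(C)OC(C)=O
F12 | step 21 | (7αH,10αH)-11-acetoxy-8β-[(tert-butyldimethylsilyl)oxy]-6β-[(4-methoxybenzyl)oxy]guai-1(5)-en-3-one, both C4 epimers | CC(C)(C)[Si](C)(C)O[C@@H]1C[C@H](C)C2=C(C(C)C(=O)C2)[C@H](OCc3ccc(OC)cc3)[C@@H]1C(C)(C)OC(C)=O
F13 | step 21 | 1α,5α-epoxide of F12 | CC(C)(C)[Si](C)(C)O[C@@H]1C[C@H](C)[C@]23CC(=O)C(C)[C@]2(O3)[C@H](OCc4ccc(OC)cc4)[C@@H]1C(C)(C)OC(C)=O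
F14 | step 12 | (4R,6S,7S)-4-[(tert-butyldimethylsilyl)oxy]-7-[(E)-2-iodoethenyl]-6-methyloxepan-2-one | O=C1C[C@H](O[Si](C)(C)C(C)(C)C)C[C@H](C)[C@@H](/C=C/I)O1
F15 | step 5 | methyl 2-[(2R,4S)-4-methyl-5-oxooxolan-2-yl]acetate | C[C@H]1C[C@H](CC(=O)OC)OC1=O
F16 | step 5 | methyl (3R,5S)-3-hydroxy-6-[methoxy(methyl)amino]-5-methyl-6-oxohexanoate | C[C@@H](C[C@@H](O)CC(=O)OC)C(=O)N(C)OC
A1 | alternative 1 | meso cyclohexanone: all-cis 4-(2-acetoxypropan-2-yl)-3,5-dihydroxycyclohexanone 3,5-acetonide (C1 ketone, C6/C8 acetonide) | O=C1C[C@@H]2OC(C)(C)O[C@H](C1)[C@H]2C(C)(C)OC(C)=O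
A2 | alternative 1 | cycloheptanone with the C10 methyl and the C6/C7/C8 array | O=C1C[C@@H]2OC(C)(C)O[C@H](C[C@@H]1C)[C@H]2C(C)(C)OC(C)=O
A3 | alternative 2 | diazoketone: cycloheptane with C1 triethylsilyloxy, C5 CH(CH3)C(=O)CHN2 side chain, C6 chloroacetate, C8 4-methoxybenzyl ether | COc1ccc(CO[C@@H]2C[C@H](C)[C@@H](O[Si](CC)(CC)CC)[C@H]([C@H](C)C(=O)C=[N+]=[N-])[C@H](OC(=O)CCl)[C@@H]2C(C)(C)OC(C)=O)cc1
A4 | alternative 2 | cis-fused cyclopentanone with the C1 quaternary triethylsilyl ether | COc1ccc(CO[C@@H]2C[C@H](C)[C@]3(O[Si](CC)(CC)CC)CC(=O)[C@@H](C)[C@@H]3[C@H](OC(=O)CCl)[C@@H]2C(C)(C)OC(C)=O)cc1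
A5 | alternative 3 | allene-yne: C2=C1=C10(CH3) allene and C4≡C5 methylalkyne joined by the C6 (silyloxy), C7 (2-acetoxypropan-2-yl), C8 (4-methoxybenzyloxy), C9 chain | C=C=C(C)C[C@@H](OCc1ccc(OC)cc1)[C@H]([C@@H](O[Si](C)(C)C(C)(C)C)C#CC)C(C)(C)OC(C)=O
A6 | alternative 3 | protected guaia-1(10),4-dien-3-one | COc1ccc(CO[C@@H]2CC(C)=C3CC(=O)C(C)=C3[C@H](O[Si](C)(C)C(C)(C)C)[C@@H]2C(C)(C)OC(C)=O)cc1
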